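**Conventions.** Atoms carry the labdane numbers of the target: ring A is C1–C5 and C10, ring B is C5–C10, C11–C12 is the chain on C9, C13–C16 the butenolide, C17 the hydroxymethyl carbon on C8. "β" is the face of the decalin that carries the C10 methyl group and H5; "α" is the other face.

## Analysis of the target

The target is a C20 labdane-type diterpenoid built on a cis-fused decalin. C4 carries a gem-dimethyl group and C10 an angular methyl group. The C8=C9 alkene is tetrasubstituted, with a hydroxymethyl group (C17) on C8 and a two-carbon chain on C9 that ends at the β-carbon of a butenolide. There are four stereocentres: C2 (S), C5 (R), C6 (S) and C10 (S). H5 and the C10 methyl are cis on the β-face, and both secondary hydroxyls (C2, C6) sit on the α-face, so they cannot both be equatorial in the same conformer of the cis-fused bicycle. The sensitive groups are the butenolide (base, nucleophilic hydride, strong reductants) and the primary allylic alcohol on an electron-rich tetrasubstituted alkene (acid, electrophilic oxidants). Any C6 ketone precursor is also fragile, because its C5–H is enolisable and its β,γ-alkene can slip into conjugation. The difficulty lies in the run of fully substituted carbons C8–C9–C10 beside C5 and the quaternary C4, in a ring fusion that must be set absolutely with no heteroatom on it, and in the remote C2 carbinol. The strategy rests on one feature: C5 and C10 are adjacent and cis, and they are flanked by C6 and C9, which are oxygenated or sp2 and stand para to each other across ring B. That is the imprint of a methyl-substituted benzoquinone double bond after cis addition of a diene that supplies C1–C4 with oxygen at C2.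

## Retrosynthetic reasoning

**Butenolide.** The lactone of target 23 is made last from the 3-substituted furan in triol 19, by photooxygenation and reduction. Only the oxidation level of C15 and C16 changes. A furan survives the organometallic, radical, electron-transfer and hydride steps that a butenolide would not, and it needs no protecting group.

**C2 carbinol.** Triol 19 comes from ketone 18, and 18 from the silyl enol ether 17. The C2 oxygen is therefore carried, masked, from the cycloaddition, and C2 is reduced only after the C6 hydroxyl is in place to bias the conformation.

**C17 hydroxyl and C6 carbinol.** The C17–O bond of 17 is traced to a C17–Si bond in 16, and the C6 hydroxyl of 16 to the ketone of 15. Keeping C17 as a carbon–silicon bond until this point leaves only one allylic oxygen in the reductive step.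

**C8=C9 alkene.** Ketone 15 is derived from enone 14 by putting the C9 oxygen back and moving the alkene to C7=C8, in conjugation with C6=O. Forward, a two-electron reduction of the enone expels the C9–O bond and kinetic protonation at C7 leaves the alkene at C8=C9. This removes the oxygen introduced by the carbonyl addition and creates the tetrasubstituted alkene in one operation.

**C8–C17 bond.** Cutting C8–C17 in 14 leads through the tethered bromide 12 to carbinol 11. C8 is the β-carbon of a vinylogous ester and sits between a fully substituted carbinol and C7. Intermolecular addition–elimination by an organocopper nucleophile is not credible there: β-alkoxy enones are poor acceptors for such reagents and the site is congested. The C9 oxygen is therefore used as an anchor for a silicon-tethered radical that reaches C8 intramolecularly, and the methoxy group is then lost by β-elimination.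

**C9–C11 bond.** Carbinol 11 is cut at C9–C11 into enedione 6 and iodide 8 (made from alcohol 7). The forward addition must choose C9=O over C6=O; the C8 methoxy group makes C6=O a vinylogous ester carbonyl and so directs the nucleophile to C9.

**C1–C10 and C4–C5 bonds (key disconnection).** Enedione 6 is cut into quinone 5 and diene 4. This closes ring A, sets C5 and C10, and delivers the C2, C6 and C9 oxygens and a leaving group on C8 in one step. The forward reaction has to pick the methyl-bearing double bond of 5, join C1 to C10 and choose one face.

**Diene.** Diene 4 comes from ketone 1 and silyl triflate 2 by kinetic enolisation.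

## Alternatives that were turned down

Alternative 1: the C5–C10 bond would be made last. A ten-membered dienedione A2 is folded by a transannular Michael addition under a chiral primary amine–thiourea catalyst: the C5 enamine of the C6 ketone attacks C10 of the (Z)-enone and gives the cis-decalindione A1.
- For: A1 already has the C8=C9 alkene, C17, C11–C12 and both ring oxygens, so the steps after the key step are fewer than in the chosen route. On that point this alternative is stronger.
- Against: A2 is a medium ring with a tetrasubstituted in-ring alkene, a gem-dimethyl group and two ketones, and no short route to it is apparent.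
- Against: the C6 ketone can form its enamine towards C7 (allylic, more acidic) as well as towards C5.
- Against: the acceptor carbon C10 is fully substituted and part of a dienone, so 1,6-addition at C8 competes.
- Against: the cis or trans outcome depends on the conformer of the macrocycle and is not enforced by the mechanism.
- Comparison: the chosen route needs more steps after the key step, but its precursor is two steps from purchased material and its cis fusion follows from the topology of a cycloaddition.

Alternative 2: C9–C10 and C5–C6 would come from an intramolecular enone–alkene photocycloaddition of the ester-tethered furanone A4, followed by retro-aldol opening of the cyclobutane (de Mayo sequence) to the bridged lactone diketone A3.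
- For: photochemical bond formation is little affected by the congestion at C10.
- For: the C2 stereocentre is present from the start and, through the tether, fixes C10 and C5 relative to it. The chosen route is weaker here, since it leaves C2 to a late, substrate-controlled reduction.
- Against: ring B is still open in A3 and must be closed by an aldol that can go in two directions.
- Against: only C11 of the side chain is present, as a lactone carbonyl that has to be reduced and extended.
- Against: C9 is epimerisable, and ester tethers adopt a conformation that disfavours the cycloaddition.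
- Against: enantiopure A4 must be secured first.
- Comparison: the route is longer and less convergent than a quinone cycloaddition that delivers ring B complete with both oxygens.

Alternative 3: C9–C10 would be closed by thermal disrotatory 6π electrocyclisation of triene A6, followed by a suprafacial hydrogen shift from C9 to C5 to give the cis-fused diene A5.
- For: A6 can be assembled convergently by cross-coupling, C2 is configured from the start, and C17 and C11–C12 are in place. On step count to the bicyclic core this alternative is as strong as the chosen one.
- Against: the closure forms a quaternary centre from a fully substituted triene terminus and is expected to be slow and reversible.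
- Against: the face of closure is controlled only by the distant C2 substituent.
- Against: hydrogen shifts in cyclohexadienes do not stop cleanly at one isomer.
- Against: A5 has no oxygen at C6, so a regio- and stereoselective oxygenation of a conjugated diene would still be needed.
- Comparison: the chosen strategy brings the C6 oxygen in with the quinone and sets the absolute configuration by a catalyst.

Key step: step 2

**Assumptions.**
- The absolute sense of induction in the key step is assigned by analogy with acrylate and quinone cycloadditions under the same catalyst family; the analogy is not unambiguous for this pairing of diene and quinone. If adduct 6 should form as the antipode, the mirror-image (S)-catalyst is used and nothing else changes.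
- 2-(Furan-3-yl)ethanol (7) and quinone 5 are taken as purchasable.

## Route

Step 1
Reactants: 1 mesityl oxide (4-methylpent-3-en-2-one); 2 triisopropylsilyl trifluoromethanesulfonate
Product: 4 4-methyl-2-(triisopropylsilyloxy)penta-1,3-diene, via lithium 4-methylpenta-1,3-dien-2-olate 3 (not isolated)
Conditions: LiN(i-Pr)2, THF, −78 °C; then 2, −78 → 0 °C
Reagents that add atoms: none
Why: Kinetic deprotonation of the enone at the α′-methyl group by the hindered amide gives the cross-conjugated dienolate, which the silyl triflate traps on oxygen (kinetic enolate O-silylation); the bulky silyl group is chosen because its enol ethers withstand strong Lewis and Brønsted acids.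

Step 2
Reactants: 5 2-methoxy-6-methyl-1,4-benzoquinone; 4 4-methyl-2-(triisopropylsilyloxy)penta-1,3-diene
Product: 6 (5R,10S) cis-fused adduct with a C2 triisopropylsilyl enol ether (C2=C3), C6 and C9 ketones and a C8 methyl enol ether (C7=C8)
Conditions: (R)-3,3-diphenyl-1-(o-tolyl)hexahydropyrrolo[1,2-c][1,3,2]oxazaborole (C24H24BNO, 20 mol%), Tf2NH (20 mol%), CH2Cl2, −78 → −40 °C
Reagents that add atoms: none
Why: The protonated oxazaborolidine binds the C6 carbonyl of 5, which is the more basic vinylogous-ester carbonyl and the only one with unsubstituted flanking positions, through the lone pair syn to C5–H with a C5–H···O contact to the ring oxygen of the catalyst. Activation through C6=O makes the methyl-bearing C10 the electrophilic β-carbon, while the methoxy-bearing C7=C8 bond is deactivated by donation, so only the C5=C10 bond reacts and the nucleophilic CH2 terminus of 4 (C1) bonds to C10 and the dimethyl terminus (C4) to C5. The closest known reaction type is the oxazaborolidinium-catalysed enantioselective Diels–Alder reaction of 2-silyloxybutadienes with methyl- and methoxy-substituted benzoquinones, together with Lewis-acid-promoted cycloadditions of 4,4-disubstituted 2-silyloxydienes with hindered enones; a diene with a dimethyl terminus under a chiral catalyst is the untested element. Ring A is closed by the (4+2) cycloaddition, probably highly asynchronous because the cis methyl group of 4 disfavours the s-cis diene: the C1–C10 bond leads and the boron enolate then closes onto the silyloxyallyl cation at C4 (Mukaiyama–Michael then Michael in the stepwise limit). C10 is set by the catalyst, one aryl group of the diarylcarbinol unit lying against one face of the C5=C10 bond so that the diene adds to the open face. C5 follows from the ring closure, because the three-atom tether formed with the first bond can only reach the same face of the enolate, so H5 and the C10 methyl are necessarily cis. The step needs site, regio- and facial selectivity; the first two are secured by the substitution pattern of 5 and the third by the catalyst.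

Step 3
Reactants: 7 2-(furan-3-yl)ethanol
Product: 8 3-(2-iodoethyl)furan
Conditions: I2, PPh3, imidazole, CH2Cl2, 0 °C → rt
Reagents that add atoms: iodine, II
Why: Appel-type iodination of a primary alcohol through the alkoxyphosphonium iodide (SN2); the buffered, non-acidic conditions spare the furan.

Step 4
Reactants: 8 3-(2-iodoethyl)furan; 6 cis-fused adduct
Product: 11 C9 carbinol (9α-hydroxy and 9β-[2-(furan-3-yl)ethyl]; C6 ketone; C7=C8 methyl enol ether; C2 silyl enol ether), via 2-(furan-3-yl)ethyllithium 9 (not isolated), via 2-(furan-3-yl)ethylcerium dichloride 10 (not isolated)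
Conditions: 8, t-BuLi (2 equiv), Et2O, −78 °C; CeCl3, THF, −78 °C; then 6, −78 °C; aq. NH4Cl
Reagents that add atoms: none
Why: Iodine–lithium exchange and transmetallation give a weakly basic organocerium reagent of the kind that adds 1,2 to hindered and enolisable ketones; C6=O is a vinylogous ester carbonyl deactivated by the C8 methoxy group, so addition should occur at C9 and without deprotonation at C5. Attack is expected from the β-face, away from ring A, and the configuration at C9 is erased in step 7, so either epimer serves.

Step 5
Reactants: 11 C9 carbinol
Product: 12 (bromomethyl)dimethylsilyl ether of 11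
Conditions: BrCH2SiMe2Cl, imidazole, 4-(dimethylamino)pyridine (cat.), DMF, rt
Reagents that add atoms: (bromomethyl)chlorodimethylsilane, C[Si](C)(Cl)CBr
Why: Silylation of the tertiary alcohol with a small chlorodimethylsilyl electrophile under nucleophilic catalysis, the usual preparation of a Nishiyama–Stork radical precursor; no strong base is present, so C5 is not enolised.

Step 6
Reactants: 12 (bromomethyl)dimethylsilyl ether
Product: 14 enone-siloxane (C6 ketone conjugated with C7=C8; five-membered ring O9–SiMe2–C17–C8), via β-methoxy ketone 13 (not isolated)
Conditions: Bu3SnH, 2,2'-azobis(2-methylpropionitrile) (cat.), PhH, 80 °C, slow addition; then 1,8-diazabicyclo[5.4.0]undec-7-ene, CH2Cl2, 0 °C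
Reagents that add atoms: none
Why: Nishiyama–Stork silicon-tethered radical cyclisation: the nucleophilic α-silylmethyl radical adds 5-exo to C8, the β-carbon of the enone, which is the polarity-matched mode and the only one that leaves a carbonyl-stabilised radical (at C7) for reduction by the stannane. The β-methoxy ketone 13 then loses methanol by E1cB elimination towards C7, the less hindered α-position, which restores the C7=C8 enone with C17 now on C8.

Step 7
Reactants: 14 enone-siloxane
Product: 15 β,γ-unsaturated ketone (C6 ketone, C8=C9 alkene, CH2SiMe2OH on C8, 2-(furan-3-yl)ethyl on C9)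
Conditions: SmI2 (2.5 equiv), THF–HMPA, −78 °C; then sat. aq. NH4Cl, −78 °C
Reagents that add atoms: none
Why: SmI2 reduction of a γ-oxygenated α,β-unsaturated ketone: two-electron reduction places carbanion character on C8, the allylic C9–O bond is expelled as the silanolate (as with γ-acyloxy and γ-alkoxy enones), and the samarium dienolate is protonated kinetically at C7, which leaves the alkene at C8=C9. C17 carries silicon and not oxygen at this stage, so C9–O is the only leaving group within reach.

Step 8
Reactants: 15 β,γ-unsaturated ketone
Product: 16 6α (6S) alcohol of 15
Conditions: NaBH4, CeCl3·7H2O, MeOH–THF, −78 °C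
Reagents that add atoms: none
Why: Fast, non-basic borohydride reduction (Luche conditions) takes the ketone before the alkene can move into conjugation or C5 can epimerise. Hydride is expected on the β-face, because the α-face of C6 is screened by C4 and its two methyl groups on the adjacent C5 (or by axial C1 in the other half-chair); this gives the 6α carbinol.

Step 9
Reactants: 16 6α alcohol
Product: 17 6α,17-diol (C2 silyl enol ether and furan retained)
Conditions: KF, KHCO3, 30% H2O2, THF–MeOH, rt
Reagents that add atoms: hydrogen peroxide, OO
Why: Tamao oxidation: the hydroxysilane is activated by fluoride and peroxide, and the allylic carbon migrates from silicon to oxygen without allylic transposition. The buffered basic medium should be tolerated by the furan, the alkene and the silyl enol ether; any enol ether cleaved here simply gives 18 early.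

Step 10
Reactants: 17 6α,17-diol
Product: 18 6α,17-dihydroxy 2-ketone
Conditions: Bu4NF, AcOH, THF, 0 °C
Reagents that add atoms: none
Why: Fluoride cleaves the O–Si bond of the silyl enol ether and the acetic acid buffer protonates the enolate, which unveils the C2 ketone without acid that could ionise the allylic alcohol.

Step 11
Reactants: 18 6α,17-dihydroxy 2-ketone
Product: 19 (2S,5R,6S,10S) 2α,6α,17-triol with the 3-substituted furan
Conditions: LiBH(s-Bu)3 (4 equiv), THF, −78 °C; MeOH, aq. NH4Cl
Reagents that add atoms: none
Why: Hydride reduction of a cyclohexanone flanked at both β-carbons by quaternary centres. In the conformer that keeps the 6α-hydroxyl equatorial, C9 and the 4α-methyl group are both axial on the α-face of ring A and flank C2, so the bulky hydride should enter equatorially from the β-face and give the 2α (2S) carbinol. This depends on that conformer being the one that reacts.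

Step 12
Reactants: 19 2α,6α,17-triol
Product: 23 target CNP0293367.1, via furan endoperoxide 20 (not isolated), via hydroxybutenolide 21 (not isolated), via hydroxy acid 22 (not isolated)
Conditions: O2, hν (visible), 5,10,15,20-tetraphenylporphyrin (cat.), i-Pr2NEt, CH2Cl2, −78 °C; then NaBH4, EtOH, 0 °C; aq. HCl to pH 3
Reagents that add atoms: dioxygen, O=O
Why: Singlet oxygen adds (4+2) to the furan, and the hindered amine removes the bridgehead proton remote from the substituent (C15), so C15 becomes the lactone carbonyl and C16 the hemiacetal carbon (base-directed photooxygenation of a 3-alkylfuran). Borohydride reduces the open aldehyde form at C16 and acidification closes the β-substituted butenolide. The C8=C9 alkene is flanked by the quaternary C10 and carries an electron-withdrawing hydroxymethyl group, and should react more slowly than the furan.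

## Compound list

1 | mesityl oxide (4-methylpent-3-en-2-one) | CC(C)=CC(C)=O | starting material
2 | triisopropylsilyl trifluoromethanesulfonate | CC(C)[Si](OS(=O)(=O)C(F)(F)F)(C(C)C)C(C)C | starting material
3 | lithium 4-methylpenta-1,3-dien-2-olate (not isolated) | [Li]OC(=C)C=C(C)C | intermediate
4 | 4-methyl-2-(triisopropylsilyloxy)penta-1,3-diene | CC(C)=CC(=C)O[Si](C(C)C)(C(C)C)C(C)C | intermediate
5 | 2-methoxy-6-methyl-1,4-benzoquinone | COC1=CC(=O)C=C(C)C1=O | starting material
6 | (5R,10S) cis-fused adduct: C2 triisopropylsilyl enol ether, C6 and C9 ketones, C8 methyl enol ether | CC1(C)C=C(O[Si](C(C)C)(C(C)C)C(C)C)C[C@]2(C)C(=O)C(OC)=CC(=O)[C@H]12 | intermediate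
7 | 2-(furan-3-yl)ethanol | OCCc1ccoc1 | starting material
8 | 3-(2-iodoethyl)furan | ICCc1ccoc1 | intermediate
9 | 2-(furan-3-yl)ethyllithium (not isolated) | [Li]CCc1ccoc1 | intermediate
10 | 2-(furan-3-yl)ethylcerium dichloride (not isolated) | Cl[Ce](Cl)CCc1ccoc1 | intermediate
11 | C9 carbinol: 9α-hydroxy, 9β-[2-(furan-3-yl)ethyl], C6 ketone, C7=C8 methyl enol ether, C2 silyl enol ether | CC1(C)C=C(O[Si](C(C)C)(C(C)C)C(C)C)C[C@]2(C)[C@@](O)(CCc3ccoc3)C(OC)=CC(=O)[C@H]12 | intermediate
12 | (bromomethyl)dimethylsilyl ether of 11 | CC1(C)C=C(O[Si](C(C)C)(C(C)C)C(C)C)C[C@]2(C)[C@@](O[Si](C)(C)CBr)(CCc3ccoc3)C(OC)=CC(=O)[C@H]12 | intermediate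
13 | β-methoxy ketone: cis-fused ring O9–SiMe2–C17–C8, 8β-methoxy, C6 ketone (not isolated) | CC1(C)C=C(O[Si](C(C)C)(C(C)C)C(C)C)C[C@]2(C)[C@]3(CCc4ccoc4)O[Si](C)(C)C[C@]3(OC)CC(=O)[C@H]12 | intermediate
14 | enone-siloxane: C6 ketone conjugated with C7=C8, ring O9–SiMe2–C17–C8 | CC1(C)C=C(O[Si](C(C)C)(C(C)C)C(C)C)C[C@]2(C)[C@]3(CCc4ccoc4)O[Si](C)(C)CC3=CC(=O)[C@H]12 | intermediate
15 | β,γ-unsaturated ketone: C6 ketone, C8=C9, CH2SiMe2OH on C8, 2-(furan-3-yl)ethyl on C9 | CC1(C)C=C(O[Si](C(C)C)(C(C)C)C(C)C)C[C@]2(C)C(CCc3ccoc3)=C(C[Si](C)(C)O)CC(=O)[C@H]12 | intermediate
16 | 6α (6S) alcohol of 15 | CC1(C)C=C(O[Si](C(C)C)(C(C)C)C(C)C)C[C@]2(C)C(CCc3ccoc3)=C(C[Si](C)(C)O)C[C@H](O)[C@H]12 | intermediate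
17 | 6α,17-diol with C2 silyl enol ether and furan | CC1(C)C=C(O[Si](C(C)C)(C(C)C)C(C)C)C[C@]2(C)C(CCc3ccoc3)=C(CO)C[C@H](O)[C@H]12 | intermediate
18 | 6α,17-dihydroxy 2-ketone with furan | CC1(C)CC(=O)C[C@]2(C)C(CCc3ccoc3)=C(CO)C[C@H](O)[C@H]12 | intermediate
19 | (2S,5R,6S,10S) 2α,6α,17-triol with 3-substituted furan | CC1(C)C[C@H](O)C[C@]2(C)C(CCc3ccoc3)=C(CO)C[C@H](O)[C@H]12 | intermediate
20 | furan endoperoxide (2,3,7-trioxabicyclo[2.2.1]hept-5-ene at C13–C16; bridgehead configuration not defined; not isolated) | CC1(C)C[C@H](O)C[C@]2(C)C(CCC3=CC4OOC3O4)=C(CO)C[C@H](O)[C@H]12 | intermediate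
21 | 16-hydroxybutenolide (mixture of C16 epimers; not isolated) | CC1(C)C[C@H](O)C[C@]2(C)C(CCC3=CC(=O)OC3O)=C(CO)C[C@H](O)[C@H]12 | intermediate
22 | (Z)-hydroxy acid: C16 hydroxymethyl and C15 carboxylic acid on the C13=C14 alkene (not isolated) | CC1(C)C[C@H](O)C[C@]2(C)C(CC/C(CO)=C/C(O)=O)=C(CO)C[C@H](O)[C@H]12 | intermediate
23 | CNP0293367.1, (2S,5R,6S,10S) | CC1(C)C[C@H](O)C[C@]2(C)C(CCC3=CC(=O)OC3)=C(CO)C[C@H](O)[C@H]12 | target

## Step count and least certain steps

Total: 12 steps. Longest linear sequence: 11 steps (steps 1, 2 and 4–12); the side-chain iodide is made in one step (step 3).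

**Step 2 (key step).** The cis methyl group of diene 4 hinders the s-cis geometry. The cycloaddition may therefore stall after the first C–C bond, or be overtaken by an uncatalysed or protodesilylating pathway with loss of enantiocontrol. The sense of induction also rests on an analogy (see Assumptions). Fallback, from 4 and 5 back to 6: the annulation is run as two separate bond formations. A catalyst-controlled Mukaiyama–Michael addition at low temperature is stopped, after silyl transfer to O6, at the open-chain silyl dienol ether F1, in which C10 is already set. Catalytic Tf2NH then promotes an intramolecular silyl-transfer Mukaiyama–Michael closure of C5 onto C4 of the pendant enone; the silyl group returns to O2 and the product is 6.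

**Step 6.** The tethered radical may fail to attack the fully substituted, methoxy-bearing C8; the outcome would then be simple reduction of the C–Br bond or 6-endo closure at C7. The base used for methanol loss may also epimerise C5. Fallback, from 11 back to 18: C17 is introduced by carbonyl methylenation at C8 and the C9 oxygen is moved to C17, not deleted. Luche reduction of 11 (NaBH4, CeCl3·7H2O) at C6 gives the allylic alcohol F2, and t-BuMe2SiCl with imidazole converts its secondary hydroxyl into the tert-butyldimethylsilyl ether F3. Oxalic acid on wet silica hydrolyses the methyl enol ether to the α-hydroxy ketone F4, and Cp2TiMe2 converts the C8 ketone into the exocyclic methylene carbinol F5. Catalytic Ph3SiOReO3 then transposes the tertiary allylic alcohol to the primary allylic alcohol F6, which has the C8=C9 alkene and the C17 hydroxyl. Bu4NF with AcOH removes both silyl groups and gives 18. These six operations replace steps 5 to 10.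

**Step 7.** The five-membered siloxane ring holds the C9–O bond near the plane of the enone. Overlap with the reduced π-system may then be poor, so that protonation at C8 (plain conjugate reduction) competes with elimination; late isomerisation of the alkene into conjugation is a second hazard. Fallback, from 14 back to 17: the siloxane is opened first, so that the group expelled is a freely rotating C17 oxygen. Tamao oxidation of 14 (KF, KHCO3, H2O2; the hindered, fully β-substituted enone should resist epoxidation under bicarbonate buffering) gives the 9,17-diol F7, and Ac2O with pyridine acetylates only the primary hydroxyl to give the monoacetate F8. SmI2 now expels the C17 acetate and gives the exocyclic methylene ketone F9, which keeps the C9 hydroxyl. Luche reduction gives the 6α,9-diol F10, and the Ph3SiOReO3-catalysed 1,3-transposition of its tertiary allylic alcohol delivers 17.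

**Step 4.** The C9 carbonyl is neopentyl. Slow addition would allow competing attack at C6, enolisation at C5 or electron transfer to the enedione. Fallback, from 6 back to 11: a slimmer sp nucleophile is used. 3-Ethynylfuran, deprotonated with n-BuLi and transmetallated with CeCl3, adds to C9 to give the propargylic carbinol F11, and hydrogenation of the alkyne over Pd/C (two equivalents of H2) gives 11.

**Step 11.** Facial selectivity depends on which conformer of the cis-fused bicycle reacts. In the other conformer the C10 methyl and the 4β-methyl are axial on the β-face, and hydride would be steered to the α-face, giving the 2β epimer. Fallback, from 18 back to 19, with no new compound: kinetic hydride attack is replaced by an electron-transfer reduction (SmI2, H2O, Et3N, THF), which gives the carbinol that is equatorial in the reacting conformer. In each conformer a bulky hydride gives the axial and an electron-transfer reduction the equatorial carbinol, so the two methods are complementary whichever conformer prevails.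

**Step 12.** Singlet oxygen may undergo an ene reaction with the tetrasubstituted C8=C9 alkene, which has three sets of allylic hydrogens, in competition with the furan. Fallback, from 19 back to 23: MnO2 oxidises only the allylic C17 alcohol to the enal F12, which makes C8=C9 electron-poor and inert to singlet oxygen. The same photooxygenation then gives the hydroxybutenolide enal F13 (not isolated), and NaBH4 with CeCl3·7H2O reduces both the lactol and the aldehyde to give 23.

## Further compounds

F1 | step 2 | open-chain Mukaiyama–Michael adduct: 6-silyloxy-8-methoxy cyclohexadienone with the 4-methyl-2-oxopent-3-enyl chain on C10 | CC(C)=CC(=O)C[C@@]1(C)C=C(O[Si](C(C)C)(C(C)C)C(C)C)C=C(OC)C1=O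
F2 | step 6 | 6α-allylic alcohol from 11 (C7=C8 methyl enol ether, 9α-hydroxyl) | CC1(C)C=C(O[Si](C(C)C)(C(C)C)C(C)C)C[C@]2(C)[C@@](O)(CCc3ccoc3)C(OC)=C[C@H](O)[C@H]12
F3 | step 6 | 6-O-tert-butyldimethylsilyl ether of F2 | CC1(C)C=C(O[Si](C(C)C)(C(C)C)C(C)C)C[C@]2(C)[C@@](O)(CCc3ccoc3)C(OC)=C[C@H](O[Si](C)(C)C(C)(C)C)[C@H]12
F4 | step 6 | 9-hydroxy 8-ketone with 6α-silyloxy group | CC1(C)C=C(O[Si](C(C)C)(C(C)C)C(C)C)C[C@]2(C)[C@@](O)(CCc3ccoc3)C(=O)C[C@H](O[Si](C)(C)C(C)(C)C)[C@H]12
F5 | step 6 | 8(17)-methylene 9-carbinol with 6α-silyloxy group | CC1(C)C=C(O[Si](C(C)C)(C(C)C)C(C)C)C[C@]2(C)[C@@](O)(CCc3ccoc3)C(=C)C[C@H](O[Si](C)(C)C(C)(C)C)[C@H]12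
F6 | step 6 | 17-hydroxy 8(9)-ene with 6α-silyloxy group and C2 silyl enol ether | CC1(C)C=C(O[Si](C(C)C)(C(C)C)C(C)C)C[C@]2(C)C(CCc3ccoc3)=C(CO)C[C@H](O[Si](C)(C)C(C)(C)C)[C@H]12
F7 | step 7 | 9,17-dihydroxy enone (C6 ketone, C7=C8) | CC1(C)C=C(O[Si](C(C)C)(C(C)C)C(C)C)C[C@]2(C)[C@@](O)(CCc3ccoc3)C(CO)=CC(=O)[C@H]12
F8 | step 7 | 17-acetate of F7 | CC1(C)C=C(O[Si](C(C)C)(C(C)C)C(C)C)C[C@]2(C)[C@@](O)(CCc3ccoc3)C(COC(C)=O)=CC(=O)[C@H]12
F9 | step 7 | 8(17)-methylene 9-hydroxy 6-ketone | CC1(C)C=C(O[Si](C(C)C)(C(C)C)C(C)C)C[C@]2(C)[C@@](O)(CCc3ccoc3)C(=C)CC(=O)[C@H]12
F10 | step 7 | 8(17)-methylene 6α,9-diol | CC1(C)C=C(O[Si](C(C)C)(C(C)C)C(C)C)C[C@]2(C)[C@@](O)(CCc3ccoc3)C(=C)C[C@H](O)[C@H]12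
F11 | step 4 | propargylic C9 carbinol with (furan-3-yl)ethynyl group | CC1(C)C=C(O[Si](C(C)C)(C(C)C)C(C)C)C[C@]2(C)[C@@](O)(C#Cc3ccoc3)C(OC)=CC(=O)[C@H]12
F0 | step 11 | none | none
F12 | step 12 | 2α,6α-dihydroxy 17-al (enal) with furan | CC1(C)C[C@H](O)C[C@]2(C)C(CCc3ccoc3)=C(C=O)C[C@H](O)[C@H]12
F13 | step 12 | 16-hydroxybutenolide 17-al (not isolated) | CC1(C)C[C@H](O)C[C@]2(C)C(CCC3=CC(=O)OC3O)=C(C=O)C[C@H](O)[C@H]12
A1 | alternative 1 | cis-decalin-2,6-dione with C8=C9 alkene and silyl-protected C12 and C17 hydroxyls | CC1(C)CC(=O)C[C@]2(C)C(CCO[Si](C)(C)C(C)(C)C)=C(CO[Si](C)(C)C(C)(C)C)CC(=O)[C@H]12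
A2 | alternative 1 | ten-membered (Z,Z)-dienedione precursor | CC1(C)CC(=O)C/C(CO[Si](C)(C)C(C)(C)C)=C(CCO[Si](C)(C)C(C)(C)C)\C(C)=C/C(=O)C1
A3 | alternative 2 | bridged δ-lactone 1,5-diketone (C6 methyl ketone on C5, hydroxyacetyl on C9; one C9 epimer) | CC1(C)C[C@H](O2)C[C@](C)([C@H](C(=O)CO)C2=O)[C@@H]1C(C)=O
A4 | alternative 2 | 3,5,5-trimethylcyclohex-3-en-1-yl 5-methyl-3-oxo-2,3-dihydrofuran-4-carboxylate (photosubstrate) | CC1=CC(C)(C)C[C@@H](C1)OC(=O)C1=C(C)OCC1=O
A5 | alternative 3 | cis-fused 6,8-diene with C10 quaternary and three silyl ethers | CC1(C)C[C@H](O[Si](C)(C)C(C)(C)C)C[C@]2(C)C(CCO[Si](C)(C)C(C)(C)C)=C(CO[Si](C)(C)C(C)(C)C)C=C[C@H]12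
A6 | alternative 3 | (6Z)-triene on the 4-silyloxy-2,6,6-trimethylcyclohexene ring | CC1=C(/C=C\C(CO[Si](C)(C)C(C)(C)C)=C\CCO[Si](C)(C)C(C)(C)C)C(C)(C)C[C@H](O[Si](C)(C)C(C)(C)C)C1
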